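**Plan**

- Retrosynthesis: the hydroxypropenyl chain is cut at its C=C bond back to a C5 methyl ester; ring B is then cut at C3a-C4 and C7-C7a into a 3-methoxy-5-carbomethoxy-2-pyrone and the silyl ketene acetal of a trans 5-aryl-4-(silyloxymethyl)-gamma-butyrolactone; the lactone is cut by an aldol disconnection at the future C2-C3 bond.
- Enabling feature (benzofuran numbering): ring B (C3a, C4, C5, C6, C7, C7a) carries O1 on C7a, OMe on C7 and the carbon chain on C5 para to O1. This is the pattern that pyrone C3-OMe and C5-CO2Me give with a ketene acetal carbon, and O1-C2-C3-C3a-C7a is a gamma-butyrolactone with C7a as its carbonyl carbon.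
- Forward order: the five-membered O-heterocycle is made first as a lactone (aldol, lactonisation); ring B is built onto it second by inverse-demand Diels-Alder reaction, loss of CO2 and aromatisation; the side chain is finished last (reduction, oxidation-Wittig, reduction, desilylation).
- Stereochemistry: C2 (R) and C3 (S) come from one Evans syn aldol directed by (R)-4-benzyl-2-oxazolidinone, the syn adduct closing to the trans lactone; both centres lie outside every later reacting site, and the E alkene comes from a stabilised ylide.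
- The pyrone comes from methyl coumalate by C3 bromination, borylation-oxidation and O-methylation, a sequence free of alkoxide nucleophiles, which would open or ring-contract the pyrone.

Key step: step 11

Remark: Ar stands for 4-(tert-butyldimethylsilyloxy)-3,5-dimethoxyphenyl and TBS for tert-butyldimethylsilyl; the boron aldolate of step 3 is assumed to lactonise during work-up, and the sp3 centres that are made and destroyed within step 11 are left unspecified.

**Route**

Step 1
Reactants: 1 syringaldehyde
Product: 2 4-(tert-butyldimethylsilyloxy)-3,5-dimethoxybenzaldehyde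
Conditions: TBSCl, imidazole, DMF, rt
Reagents that add atoms: tert-butyldimethylsilyl chloride, CC(C)(C)[Si](C)(C)Cl
Why: Silyl ether formation at the phenol (imidazole-mediated silylation) masks the only acidic OH before the enolate chemistry and is removable by fluoride at the end.

Step 2
Reactants: 3 (R)-4-benzyl-2-oxazolidinone; 4 methyl 4-chloro-4-oxobutanoate
Product: 5 methyl 4-[(4R)-4-benzyl-2-oxo-1,3-oxazolidin-3-yl]-4-oxobutanoate
Conditions: Et3N, DMAP (cat.), CH2Cl2, 0 °C to rt
Reagents that add atoms: none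
Why: N-Acylation of the oxazolidinone (nucleophilic acyl substitution under DMAP catalysis) takes place at the acid chloride and leaves the methyl ester for the later lactonisation.

Step 3
Reactants: 5 methyl 4-[(4R)-4-benzyl-2-oxo-1,3-oxazolidin-3-yl]-4-oxobutanoate; 2 4-(tert-butyldimethylsilyloxy)-3,5-dimethoxybenzaldehyde
Product: 8 (4R)-4-benzyl-3-{[(2R,3R)-2-Ar-5-oxooxolan-3-yl]carbonyl}-1,3-oxazolidin-2-one, via boron Z-enolate 6 (not isolated), via syn aldol adduct 7 (not isolated)
Conditions: Bu2BOTf, i-Pr2NEt, CH2Cl2, 0 °C; 2, −78 to 0 °C; pH 7 buffer, MeOH, H2O2, 0 °C; then PPTS (cat.), CH2Cl2, rt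
Reagents that add atoms: dibutylboron triflate, CCCCB(CCCC)OS(=O)(=O)C(F)(F)F (boron group of intermediate 6 only; no atoms in 8)
Why: Evans syn aldol reaction: the Z boron enolate 6 reacts through a Zimmerman-Traxler chair in which the aldehyde approaches the enolate face away from the benzyl group, which sets the carbinol carbon (R, later C2) and the alpha carbon (R, later C3) together, and the gamma-hydroxy ester 7 then lactonises with loss of methanol to the trans lactone, because a syn aldol places the aryl and acyl groups on opposite faces of the five-membered ring.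

Step 4
Reactants: 8 (4R)-4-benzyl-3-{[(2R,3R)-2-Ar-5-oxooxolan-3-yl]carbonyl}-1,3-oxazolidin-2-one
Product: 10 (2R,3R)-2-Ar-5-oxooxolane-3-carboxylic acid, via peroxy acid 9 (not isolated)
Conditions: LiOH, H2O2, THF/H2O, 0 °C; Na2SO3; then HCl to pH 3
Reagents that add atoms: hydrogen peroxide (acting as lithium hydroperoxide), OO
Why: Evans auxiliary hydrolysis: hydroperoxide attacks the exocyclic imide carbonyl in preference to the ring carbamate, sulfite reduces peroxy acid 9, any opened lactone recloses on acidification, and neither stereocentre is enolised at 0 °C.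

Step 5
Reactants: 10 (2R,3R)-2-Ar-5-oxooxolane-3-carboxylic acid
Product: 11 (4S,5R)-5-Ar-4-(hydroxymethyl)oxolan-2-one
Conditions: BH3·SMe2, THF, 0 °C to rt; MeOH
Reagents that add atoms: none
Why: Chemoselective borane reduction: the carboxylic acid is reduced through its acyloxyborane much faster than the lactone, so only the future C9 reaches the alcohol oxidation level.

Step 6
Reactants: 11 (4S,5R)-5-Ar-4-(hydroxymethyl)oxolan-2-one
Product: 12 (4S,5R)-5-Ar-4-[(tert-butyldimethylsilyloxy)methyl]oxolan-2-one
Conditions: TBSCl, imidazole, CH2Cl2, 0 °C to rt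
Reagents that add atoms: tert-butyldimethylsilyl chloride, CC(C)(C)[Si](C)(C)Cl
Why: Silylation of the primary alcohol (silyl ether formation) is done at once so that the hydroxyl cannot translactonise onto the lactone carbonyl and is inert to the amide base of step 7.

Step 7
Reactants: 12 (4S,5R)-5-Ar-4-[(tert-butyldimethylsilyloxy)methyl]oxolan-2-one
Product: 13 (2R,3S)-2-Ar-3-[(TBSO)methyl]-5-(trimethylsilyloxy)-2,3-dihydrofuran (trimethylsilyl ketene acetal of 12)
Conditions: LiN(i-Pr)2 added to 12 and Me3SiCl, THF, −78 °C to rt; volatiles removed, pentane, filtration under Ar; used crude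
Reagents that add atoms: chlorotrimethylsilane, C[Si](C)(C)Cl
Why: Kinetic enolisation at the lactone alpha carbon with in situ O-silylation (silyl ketene acetal formation) gives the electron-rich C=C bond needed for step 11; the beta carbon carries no leaving group and neither stereocentre is acidic, so the trans arrangement is kept.

Step 8
Reactants: 14 methyl coumalate
Product: 16 methyl 3-bromo-2-oxo-2H-pyran-5-carboxylate, via trans-3,4-dibromide 15 (not isolated)
Conditions: Br2, CH2Cl2, 0 °C to rt; then Et3N, 0 °C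
Reagents that add atoms: bromine, BrBr
Why: Electrophilic bromination at C3 by addition-elimination: bromine adds across the C3=C4 bond of the pyrone, whose C3 is the nucleophilic terminus of the vinylogous enol ester, and Et3N removes HBr from dibromide 15 to restore the pyrone.

Step 9
Reactants: 16 methyl 3-bromo-2-oxo-2H-pyran-5-carboxylate
Product: 18 methyl 3-hydroxy-2-oxo-2H-pyran-5-carboxylate, via pinacol boronate 17 (not isolated)
Conditions: B2pin2, PdCl2(dppf) (cat.), KOAc, 1,4-dioxane, 80 °C; filtered crude, then KHSO5 (as 2KHSO5·KHSO4·K2SO4), acetone/H2O, 0 °C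
Reagents that add atoms: potassium peroxymonosulfate, [K+].[O-]S(=O)(=O)OO (hydroxyl oxygen of 18); bis(pinacolato)diboron, CC1(C)OB(OC1(C)C)B1OC(C)(C)C(C)(C)O1 (boron group of intermediate 17 only)
Why: Miyaura borylation followed by oxidation of the C-B bond: zerovalent palladium inserts into the C3-Br bond, acetate-assisted transmetalation with B2pin2 gives boronate 17, and peroxymonosulfate converts it into the enol by 1,2-migration from boron to oxygen, a sequence that needs no alkoxide or hydroxide.

Step 10
Reactants: 18 methyl 3-hydroxy-2-oxo-2H-pyran-5-carboxylate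
Product: 19 methyl 3-methoxy-2-oxo-2H-pyran-5-carboxylate
Conditions: MeI, K2CO3, acetone, rt
Reagents that add atoms: iodomethane, CI
Why: O-Methylation of the acidic 3-hydroxy pyrone (Williamson ether synthesis) with carbonate, a base too weak and too poorly nucleophilic to attack C6 of the pyrone.

Step 11
Reactants: 13 (2R,3S)-2-Ar-3-[(TBSO)methyl]-5-(trimethylsilyloxy)-2,3-dihydrofuran; 19 methyl 3-methoxy-2-oxo-2H-pyran-5-carboxylate
Product: 22 methyl (2R,3S)-2-Ar-3-[(TBSO)methyl]-7-methoxy-2,3-dihydro-1-benzofuran-5-carboxylate, via bridged lactone adduct 20 (not isolated), via tetrahydrobenzofuran diene 21 (not isolated)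
Conditions: 19 (1.3 equiv), MeC(OSiMe3)=NSiMe3 (1.5 equiv), toluene, 100 °C, sealed tube
Reagents that add atoms: none
Why: The electron-rich C4=C5 bond of ketene acetal 13 adds across C3/C6 of the electron-poor 2-pyrone 19 in an inverse-electron-demand Diels-Alder reaction (probably asynchronous, the nucleophilic acetal beta carbon bonding first to pyrone C6), the bridged lactone 20 extrudes CO2 by retro-(4+2) cycloaddition, and diene 21 aromatises by ionisation of the C7a-OSiMe3 bond to an O1-stabilised arenium ion that loses H-3a. The closest known reaction type is the conversion of coumalates with ketene acetals into para-alkoxybenzoates with loss of CO2 and alcohol. Ring B is closed as a six-membered carbocycle by intermolecular (4+2) annulation onto the C3a-C7a edge of the preformed dihydrofuran (new bonds C3a-C4 and C7-C7a, the five-membered ring staying intact), so no ring-closure constraint applies. No stereocentre is created that survives: the sp3 centres at C3a and C7a vanish on aromatisation, and C2 and C3 lie outside the reacting pi system, are not acidic under these neutral conditions and keep the trans relationship set in step 3. The regiochemistry needed, acetal beta carbon to pyrone C6 and acetal carbon to the methoxy-bearing C3, is secured by the polarisation of both partners, C6 being the electrophilic terminus beta to the ester and C3 the enolate-like terminus that closes onto the oxocarbenium carbon. The chemoselectivity needed in the aromatisation, loss of trimethylsilanol and not of O1, is secured by the better leaving-group ability of silanolate, the better donor ability of the ring ether oxygen and the absence of base (which would favour anti elimination of O1), while the silylating additive captures the silanol before it can protonate unreacted 13.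

Step 12
Reactants: 22 methyl (2R,3S)-2-Ar-3-[(TBSO)methyl]-7-methoxy-2,3-dihydro-1-benzofuran-5-carboxylate
Product: 23 {(2R,3S)-2-Ar-3-[(TBSO)methyl]-7-methoxy-2,3-dihydro-1-benzofuran-5-yl}methanol
Conditions: i-Bu2AlH, CH2Cl2, −78 °C; aq. KNaC4H4O6
Reagents that add atoms: none
Why: Hydride reduction of the aryl ester to the benzylic alcohol with i-Bu2AlH, which leaves both silyl ethers and the benzylic ether bond C2-O1 untouched.

Step 13
Reactants: 23 {(2R,3S)-2-Ar-3-[(TBSO)methyl]-7-methoxy-2,3-dihydro-1-benzofuran-5-yl}methanol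
Product: 25 ethyl (2E)-3-{(2R,3S)-2-Ar-3-[(TBSO)methyl]-7-methoxy-2,3-dihydro-1-benzofuran-5-yl}prop-2-enoate, via aldehyde 24 (not isolated)
Conditions: MnO2, Ph3P=CHCO2Et, CH2Cl2, rt to 40 °C
Reagents that add atoms: ethyl (triphenylphosphoranylidene)acetate, CCOC(=O)C=P(c1ccccc1)(c1ccccc1)c1ccccc1
Why: Tandem oxidation-Wittig reaction: MnO2 oxidises only the benzylic alcohol, and the stabilised ylide traps aldehyde 24 as it forms to give the E enoate under the thermodynamic control usual for stabilised ylides.

Step 14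
Reactants: 25 ethyl (2E)-3-{(2R,3S)-2-Ar-3-[(TBSO)methyl]-7-methoxy-2,3-dihydro-1-benzofuran-5-yl}prop-2-enoate
Product: 26 (2E)-3-{(2R,3S)-2-Ar-3-[(TBSO)methyl]-7-methoxy-2,3-dihydro-1-benzofuran-5-yl}prop-2-en-1-ol
Conditions: i-Bu2AlH, CH2Cl2, −78 °C; aq. KNaC4H4O6
Reagents that add atoms: none
Why: 1,2-Reduction of the enoate with i-Bu2AlH at low temperature gives the allylic alcohol without conjugate reduction or loss of the E geometry.

Step 15
Reactants: 26 (2E)-3-{(2R,3S)-2-Ar-3-[(TBSO)methyl]-7-methoxy-2,3-dihydro-1-benzofuran-5-yl}prop-2-en-1-ol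
Product: 27 4-[(2R,3S)-3-(hydroxymethyl)-5-[(1E)-3-hydroxyprop-1-en-1-yl]-7-methoxy-2,3-dihydro-1-benzofuran-2-yl]-2,6-dimethoxyphenol
Conditions: Bu4NF, AcOH, THF, 0 °C to rt
Reagents that add atoms: none
Why: Fluoride-mediated desilylation removes the aryl and the primary silyl ether together, and the acetic acid buffer keeps the freed phenol protonated so that the C2-O1 bond is not opened through a quinone methide.

**Compound list**

1 | syringaldehyde (4-hydroxy-3,5-dimethoxybenzaldehyde) | COc1cc(C=O)cc(OC)c1O | starting material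
2 | 4-(tert-butyldimethylsilyloxy)-3,5-dimethoxybenzaldehyde | COc1cc(C=O)cc(OC)c1O[Si](C)(C)C(C)(C)C | intermediate
3 | (R)-4-benzyl-2-oxazolidinone | O=C1N[C@H](Cc2ccccc2)CO1 | starting material
4 | methyl 4-chloro-4-oxobutanoate | COC(=O)CCC(=O)Cl | starting material
5 | methyl 4-[(4R)-4-benzyl-2-oxo-1,3-oxazolidin-3-yl]-4-oxobutanoate | COC(=O)CCC(=O)N1[C@H](Cc2ccccc2)COC1=O | intermediate
6 | dibutylboron Z-enolate of 5 | COC(=O)C/C=C(\OB(CCCC)CCCC)N1[C@H](Cc2ccccc2)COC1=O | intermediate (not isolated)
7 | methyl (3R,4R)-3-{[(4R)-4-benzyl-2-oxo-1,3-oxazolidin-3-yl]carbonyl}-4-[4-(tert-butyldimethylsilyloxy)-3,5-dimethoxyphenyl]-4-hydroxybutanoate (syn aldol adduct) | COc1cc([C@@H]([C@@H](CC(=O)OC)C(=O)N2[C@H](Cc3ccccc3)COC2=O)O)cc(OC)c1O[Si](C)(C)C(C)(C)C | intermediate (not isolated)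
8 | (4R)-4-benzyl-3-{[(2R,3R)-2-[4-(tert-butyldimethylsilyloxy)-3,5-dimethoxyphenyl]-5-oxooxolan-3-yl]carbonyl}-1,3-oxazolidin-2-one (trans lactone imide) | COc1cc([C@@H]2OC(=O)C[C@H]2C(=O)N3[C@H](Cc4ccccc4)COC3=O)cc(OC)c1O[Si](C)(C)C(C)(C)C | intermediate
9 | (2R,3R)-2-[4-(tert-butyldimethylsilyloxy)-3,5-dimethoxyphenyl]-5-oxooxolane-3-carboperoxoic acid | COc1cc([C@@H]2OC(=O)C[C@H]2C(=O)OO)cc(OC)c1O[Si](C)(C)C(C)(C)C | intermediate (not isolated)
10 | (2R,3R)-2-[4-(tert-butyldimethylsilyloxy)-3,5-dimethoxyphenyl]-5-oxooxolane-3-carboxylic acid | COc1cc([C@@H]2OC(=O)C[C@H]2C(=O)O)cc(OC)c1O[Si](C)(C)C(C)(C)C | intermediate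
11 | (4S,5R)-5-[4-(tert-butyldimethylsilyloxy)-3,5-dimethoxyphenyl]-4-(hydroxymethyl)oxolan-2-one | COc1cc([C@@H]2OC(=O)C[C@H]2CO)cc(OC)c1O[Si](C)(C)C(C)(C)C | intermediate
12 | (4S,5R)-5-[4-(tert-butyldimethylsilyloxy)-3,5-dimethoxyphenyl]-4-[(tert-butyldimethylsilyloxy)methyl]oxolan-2-one | COc1cc([C@@H]2OC(=O)C[C@H]2CO[Si](C)(C)C(C)(C)C)cc(OC)c1O[Si](C)(C)C(C)(C)C | intermediate
13 | (2R,3S)-2-[4-(tert-butyldimethylsilyloxy)-3,5-dimethoxyphenyl]-3-[(tert-butyldimethylsilyloxy)methyl]-5-(trimethylsilyloxy)-2,3-dihydrofuran (trimethylsilyl ketene acetal of 12) | COc1cc([C@@H]2OC(O[Si](C)(C)C)=C[C@H]2CO[Si](C)(C)C(C)(C)C)cc(OC)c1O[Si](C)(C)C(C)(C)C | intermediate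
14 | methyl coumalate (methyl 2-oxo-2H-pyran-5-carboxylate) | COC(=O)C1=COC(=O)C=C1 | starting material
15 | methyl trans-3,4-dibromo-2-oxo-3,4-dihydro-2H-pyran-5-carboxylate (racemic, one enantiomer drawn) | COC(=O)C1=COC(=O)[C@H](Br)[C@H]1Br | intermediate (not isolated)
16 | methyl 3-bromo-2-oxo-2H-pyran-5-carboxylate | COC(=O)C1=COC(=O)C(Br)=C1 | intermediate
17 | methyl 2-oxo-3-(4,4,5,5-tetramethyl-1,3,2-dioxaborolan-2-yl)-2H-pyran-5-carboxylate | COC(=O)C1=COC(=O)C(B2OC(C)(C)C(C)(C)O2)=C1 | intermediate (not isolated)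
18 | methyl 3-hydroxy-2-oxo-2H-pyran-5-carboxylate | COC(=O)C1=COC(=O)C(O)=C1 | intermediate
19 | methyl 3-methoxy-2-oxo-2H-pyran-5-carboxylate | COC(=O)C1=COC(=O)C(OC)=C1 | intermediate
20 | bridged lactone cycloadduct of 13 and 19 (2-oxabicyclo[2.2.2]oct-7-en-3-one fused to the 2-aryl-3-(silyloxymethyl)oxolane; OSiMe3 on the ketal carbon, OMe on the bridgehead next to the lactone carbonyl, CO2Me on the alkene; mixture at the new centres) | COc1cc([C@@H]2OC3(O[Si](C)(C)C)C4(OC)C=C(C(=O)OC)C(OC4=O)C3[C@H]2CO[Si](C)(C)C(C)(C)C)cc(OC)c1O[Si](C)(C)C(C)(C)C | intermediate (not isolated)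
21 | methyl (2R,3S)-2-[4-(tert-butyldimethylsilyloxy)-3,5-dimethoxyphenyl]-3-[(tert-butyldimethylsilyloxy)methyl]-7-methoxy-7a-(trimethylsilyloxy)-2,3,3a,7a-tetrahydro-1-benzofuran-5-carboxylate (cis-fused; C3a/C7a unspecified) | COc1cc([C@@H]2OC3(O[Si](C)(C)C)C(OC)=CC(C(=O)OC)=CC3[C@H]2CO[Si](C)(C)C(C)(C)C)cc(OC)c1O[Si](C)(C)C(C)(C)C | intermediate (not isolated)
22 | methyl (2R,3S)-2-[4-(tert-butyldimethylsilyloxy)-3,5-dimethoxyphenyl]-3-[(tert-butyldimethylsilyloxy)methyl]-7-methoxy-2,3-dihydro-1-benzofuran-5-carboxylate | COc1cc([C@@H]2Oc3c(OC)cc(C(=O)OC)cc3[C@H]2CO[Si](C)(C)C(C)(C)C)cc(OC)c1O[Si](C)(C)C(C)(C)C | intermediate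
23 | {(2R,3S)-2-[4-(tert-butyldimethylsilyloxy)-3,5-dimethoxyphenyl]-3-[(tert-butyldimethylsilyloxy)methyl]-7-methoxy-2,3-dihydro-1-benzofuran-5-yl}methanol | COc1cc([C@@H]2Oc3c(OC)cc(CO)cc3[C@H]2CO[Si](C)(C)C(C)(C)C)cc(OC)c1O[Si](C)(C)C(C)(C)C | intermediate
24 | (2R,3S)-2-[4-(tert-butyldimethylsilyloxy)-3,5-dimethoxyphenyl]-3-[(tert-butyldimethylsilyloxy)methyl]-7-methoxy-2,3-dihydro-1-benzofuran-5-carbaldehyde | COc1cc([C@@H]2Oc3c(OC)cc(C=O)cc3[C@H]2CO[Si](C)(C)C(C)(C)C)cc(OC)c1O[Si](C)(C)C(C)(C)C | intermediate (not isolated)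
25 | ethyl (2E)-3-{(2R,3S)-2-[4-(tert-butyldimethylsilyloxy)-3,5-dimethoxyphenyl]-3-[(tert-butyldimethylsilyloxy)methyl]-7-methoxy-2,3-dihydro-1-benzofuran-5-yl}prop-2-enoate | COc1cc([C@@H]2Oc3c(OC)cc(/C=C/C(=O)OCC)cc3[C@H]2CO[Si](C)(C)C(C)(C)C)cc(OC)c1O[Si](C)(C)C(C)(C)C | intermediate
26 | (2E)-3-{(2R,3S)-2-[4-(tert-butyldimethylsilyloxy)-3,5-dimethoxyphenyl]-3-[(tert-butyldimethylsilyloxy)methyl]-7-methoxy-2,3-dihydro-1-benzofuran-5-yl}prop-2-en-1-ol | COc1cc([C@@H]2Oc3c(OC)cc(/C=C/CO)cc3[C@H]2CO[Si](C)(C)C(C)(C)C)cc(OC)c1O[Si](C)(C)C(C)(C)C | intermediate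
27 | 4-[(2R,3S)-3-(hydroxymethyl)-5-[(1E)-3-hydroxyprop-1-en-1-yl]-7-methoxy-2,3-dihydro-1-benzofuran-2-yl]-2,6-dimethoxyphenol | COc1cc([C@@H]2Oc3c(OC)cc(/C=C/CO)cc3[C@H]2CO)cc(OC)c1O | target

**Step count**

Total: 15 steps. Longest linear sequence: 11 steps (step 1 or 2, then 3, 4, 5, 6, 7, 11, 12, 13, 14, 15); the pyrone branch (steps 8 to 10) is three steps and joins at step 11.

**Steps most likely to fail**

Step 11. What may go wrong: diene 21 aromatises by anti elimination across C3a-C7a that expels the ring oxygen O1 instead of trimethylsilanol, so that the dihydrofuran opens. The fallback still sets out from 13 and 19 under the same heating but takes the opened material on deliberately. Aqueous citric acid work-up removes the aryl trimethylsilyl ether and should deliver methyl 3-[(1R,2S)-1-[4-(tert-butyldimethylsilyloxy)-3,5-dimethoxyphenyl]-3-(tert-butyldimethylsilyloxy)-1-hydroxypropan-2-yl]-4-hydroxy-5-methoxybenzoate F1. Catalytic TsOH in CH2Cl2 at 0 °C then ionises the electron-rich benzylic alcohol, and the phenol closes the five-membered ring on the cation anti to the untouched C3 substituent (acid-mediated SN1 etherification, the established closure of 2-aryl-2,3-dihydrobenzofurans). This should give trans 22, where the route is rejoined; C3 is never touched, so the enantiomeric series is kept.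

Step 9. What may go wrong: protodeboronation of the electron-poor alkenyl boronate, or attack of acetate or water at C6 of the pyrone during the palladium-catalysed borylation, so that the hydroxy pyrone is not obtained. The fallback moves the oxygenation from the pyrone to the finished arene. Bromopyrone 16, a recognised diene for electron-rich alkenes, is heated with 13 under the conditions of step 11. With the same polarity-controlled regiochemistry and loss of CO2 and silanol it should give methyl (2R,3S)-7-bromo-2-[4-(tert-butyldimethylsilyloxy)-3,5-dimethoxyphenyl]-3-[(tert-butyldimethylsilyloxy)methyl]-2,3-dihydro-1-benzofuran-5-carboxylate F2. Palladium-catalysed C-O coupling of this aryl bromide with methanol (Pd2(dba)3, t-BuBrettPhos, Cs2CO3, MeOH, toluene, 60 °C) then installs the C7 methoxy group and returns to 22.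

Step 7. What may go wrong: competing C-silylation of the enolate and hydrolysis of the trimethylsilyl ketene acetal during the non-aqueous isolation, which returns lactone 12. The fallback sets out from 12 and uses soft enolisation without strong base (t-BuMe2SiOTf, Et3N, CH2Cl2, 0 °C). This should give the more robust (2R,3S)-2-[4-(tert-butyldimethylsilyloxy)-3,5-dimethoxyphenyl]-3-[(tert-butyldimethylsilyloxy)methyl]-5-(tert-butyldimethylsilyloxy)-2,3-dihydrofuran F3, which tolerates filtration through basic alumina. Heated with 19 in toluene it should undergo the same cycloaddition, lose CO2 and tert-butyldimethylsilanol, and so rejoin the route at 22 without passing through 13.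

Further compounds
F1 | step 11 | methyl 3-[(1R,2S)-1-[4-(tert-butyldimethylsilyloxy)-3,5-dimethoxyphenyl]-3-(tert-butyldimethylsilyloxy)-1-hydroxypropan-2-yl]-4-hydroxy-5-methoxybenzoate | COc1cc([C@H](O)[C@H](CO[Si](C)(C)C(C)(C)C)c2cc(C(=O)OC)cc(OC)c2O)cc(OC)c1O[Si](C)(C)C(C)(C)C
F2 | step 9 | methyl (2R,3S)-7-bromo-2-[4-(tert-butyldimethylsilyloxy)-3,5-dimethoxyphenyl]-3-[(tert-butyldimethylsilyloxy)methyl]-2,3-dihydro-1-benzofuran-5-carboxylate | COc1cc([C@@H]2Oc3c(Br)cc(C(=O)OC)cc3[C@H]2CO[Si](C)(C)C(C)(C)C)cc(OC)c1O[Si](C)(C)C(C)(C)C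
F3 | step 7 | (2R,3S)-2-[4-(tert-butyldimethylsilyloxy)-3,5-dimethoxyphenyl]-3-[(tert-butyldimethylsilyloxy)methyl]-5-(tert-butyldimethylsilyloxy)-2,3-dihydrofuran | COc1cc([C@@H]2OC(O[Si](C)(C)C(C)(C)C)=C[C@H]2CO[Si](C)(C)C(C)(C)C)cc(OC)c1O[Si](C)(C)C(C)(C)C
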